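The other conformer charged cannot account for the isomer of the product: in the blue run that charge is 4.76% of the material, yet the isomer reads 42.5% at 1.04 d. Starting material must feed it, and that costs partner.

| flask | starting material | partner | other conformer | remark | time |
|---|---|---|---|---|---|
| blue | 0.10 M | 0.15 M | 0.0050 M | run made earlier |  |
| ochre | 0.10 M | 0.15 M | 0.020 M | run made earlier |  |
| flask | 0.10 M | 0.150 M | 0.0100 M |  | 15 d |

| run | time / d | target / % | isomer of the product / % |
|---|---|---|---|
| blue | 1.04 | 5.6 | 42.5 |
| blue | 3.00 | 4.1 | 52.0 |
| blue | 6.00 | 3.1 | 54.2 |
| blue | 8.00 | 2.7 | 54.8 |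
| blue | 12.0 | 3.0 | 55.0 |
| ochre | 2.50 | 3.1 | 52.9 |
| ochre | 5.00 | 1.6 | 56.3 |
| ochre | 8.00 | 1.4 | 56.8 |
| ochre | 10.0 | 0.6 | 57.6 |
| ochre | 12.0 | 1.4 | 58.0 |

(readings scatter by 0.3 percentage points)



- ratio of target to isomer of the product at 40 min
- ratio of target to isomer of the product at 15 d

So I carry one number for the new flask: the coverage, moles of partner charged per mole of starting material and other conformer together, here 1.36.

Suppose first one step, partner + other conformer to isomer, on the charge as it stands. This flask then asks for 0.0909 partner per mole charged.

Add the feed from starting material. Target and isomer together read 58.0% in the blue run at 12.0 d, so the demand rises to that share.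

Add the rest, the 42.0% of the blue charge that the readings do not show. If each mole of it took one partner, the demand would reach 1.

The coverage is above that, so I reckon partner stays in excess and the material is the limiting reagent. I therefore expect the late ratio to lie between the last ratios of blue, 0.0545, and ochre, 0.0241. Both runs were first read later than 40 min, blue at 1.04 d and ochre at 2.50 d, and coverage gives no early ratio.

The forecast gives 0.22 at 40 min and 0.035 at 15 d: “By 15 d the flask should have reached this plateau.”

The flask gives 0.466 at 40 min and 0.0385 at 15 d. At 15 d it holds 0.0278 M of homo dimer, two partner in each. With 5.0% of its partner left, it has used 1.30 partner per mole charged, above the 1 I allowed.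

    starting material ⇌ other conformer (K = 0.180, k = 0.0930 h⁻¹)
    starting material + partner → target (k = 0.190 M⁻¹ h⁻¹)
    partner + other conformer → isomer of the product (k = 3.90 M⁻¹ h⁻¹)
    2 partner → homo dimer (k = 0.110 M⁻¹ h⁻¹)
    starting material + target → side product (k = 2.10 M⁻¹ h⁻¹)

A neighbour charged with 0.090 M of partner has coverage 0.818, below that use, so its partner should give out first. At 15 d it holds 0.140% of its own partner beside 12.5% of starting material, and its late ratio is 3.61 × 10⁻⁴.

The earlier runs and the new flask are simulated on assumed constants; scatter was added.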